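Start with what stops.

| setting | Saturday's | Friday's | flask |
|---|---|---|---|
| left-handed substrate | 11 mM | 5.5 mM | 11 mM |
| right-handed substrate | 11 mM | 5.5 mM | 11 mM |
| coupling partner | 16.5 mM | 16.5 mM | 16.5 mM |
| free catalyst | 7.4 µM | 7.4 µM | 7.4 µM |
| remark | the very flask that is asked about, followed so far | run made earlier |  |



| Saturday's: time / min | Saturday's: left-handed product / % | Friday's: time / min | Friday's: left-handed product / % |
|---|---|---|---|
| 0.333 | 3.8 | 0.833 | 9.7 |
| 1.00 | 7.2 | 2.50 | 13.7 |
| 2.00 | 10.7 | 5.00 | 17.4 |
| 3.00 | 12.0 | 8.00 | 19.8 |
| 4.00 | 13.1 | 10.0 | 19.5 |

(each reading ± 0.5 percentage points)



- free catalyst is single-handed; left-handed substrate and right-handed substrate are mirror images of each other, charged as a racemate, each of them at the stated concentration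
- steps that have been proposed: free catalyst + left-handed substrate <-> catalyst intermediate A; free catalyst + right-handed substrate <-> catalyst intermediate B; coupling partner + catalyst intermediate A -> free catalyst + left-handed product; coupling partner + catalyst intermediate B -> free catalyst + right-handed product; 2 coupling partner -> homo dimer
- no earlier run changes the charge of free catalyst; that part of a forecast is a guess
- no earlier run changes the charge of coupling partner; that part of a forecast is a guess



* factor on the rate of making left-handed product when 5.0% of the left-handed substrate and right-handed substrate together are converted if coupling partner is charged twice over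
* factor on the rate when 5.0% of the left-handed substrate and right-handed substrate together are converted if free catalyst is charged at 1.5 µM instead



Friday's flask stands flat near 19.5%, less than the 50.0% that its left-handed substrate could give. So I take the coupling partner as the limiting reagent, lost mostly to homo dimer. If that loss runs second-order, [coupling partner] falls roughly as one over time, and the product gains equal steps for equal factors of time.

That step gives the quantity to carry: the reach, the left-handed product made while [coupling partner] falls by a factor e. From Saturday's readings:

reach = (13.1% − 7.2%) / ln(4.00 min / 1.00 min) = 4.26%

[coupling partner] / charge = exp(−left-handed product / reach)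

Now draw Saturday's curve. It starts steeply, with 3.8% by 0.333 min. The knee, where [coupling partner] has halved, comes at

reach × ln(2) = 2.95%

This lies below the first reading, so the knee comes within about 0.259 min. At the last reading the rule leaves 4.60% of the coupling partner. Treat that remainder as a small correction: if every bit of it went to left-handed product, it would add 3.45%, so I estimate the level below 16.6%.

Doubling the coupling partner leaves the reach alone in this picture, so my factor is 2. At 1.5 µM the reach shrinks with the catalyst. Assuming a left-handed share of 2/3, I get

0.203 × 0.0459 = 0.00931

The forecast says 1.9 and 0.008, holding that “the partner has mostly dimerised by then”.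

The simulation gives 2.05 and 0.0181.

    free catalyst + left-handed substrate ⇌ catalyst intermediate A (K = 49.9 /M, k = 35900 /M/s)
    free catalyst + right-handed substrate ⇌ catalyst intermediate B (K = 32.7 /M, k = 6170 /M/s)
    coupling partner + catalyst intermediate A → free catalyst + left-handed product (k = 1890 /M/s)
    coupling partner + catalyst intermediate B → free catalyst + right-handed product (k = 906 /M/s)
    2 coupling partner → homo dimer (k = 1.26 /M/s)

In this flask at 1.00 min, 7.81% of left-handed product put through the reach gives 16.0% of the coupling partner, and the flask holds 23.5%. In the 1.5 µM flask, taking out the catalyst factor leaves 0.0893 for the extra fall of [coupling partner], about twice my 0.0459. Back in this flask, half of the homo dimer path's turnover up to 10.0 min is done by 0.255 min, and 73.4% of the coupling partner has gone that way by 10.0 min. At that time 0.69% of the coupling partner remains, against 71% of the left-handed substrate.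

The readings are calculated with constants of no real substance; the scatter is artificial.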